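Ring A (C1–C5, C10) carries its oxygen at C1 para to the one-carbon branch C15 on C4, which makes it the retron of a Diels–Alder adduct between a 2-silyloxy-1,3-diene (C2=C1(OSi)–C10=C5) and prop-2-ynal (C3≡C4–C15). One enantioselective [4+2] cycloaddition therefore forms C2–C3 and C4–C5 together, sets C5 and leaves a C1=C10 enol silane and a C3=C4 enal. These two handles serve for an epoxide transposition to the 3β-ol with the C4=C15 methylene and for anti-selective quaternisation of C10; ring B (C5–C10) is closed last by an intramolecular CrCl2-mediated allylation that delivers the C6 hydroxyl and the C7 acrylate ester.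

Key step: step 3

Remark on numbering: locants are those of the eudesmane skeleton of the target (C14 = methyl on C10, C15 = exocyclic carbon on C4, C11–C13 = acrylate unit on C7); β is the face of C14.
Remark on configuration: the enantiomer of the oxazaborolidinium catalyst of step 3 is chosen so that it delivers the C5 configuration shown.

Step 1
Reactants: 1 2-[(4-methoxybenzyl)oxy]acetaldehyde; 2 diethyl (3-oxobutan-2-yl)phosphonate
Product: 3 (E)-5-[(4-methoxybenzyl)oxy]-3-methylpent-3-en-2-one
Conditions: LiCl, i-Pr2NEt, MeCN, 0 °C to rt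
Reagents that add atoms: none
Why: Horner–Wadsworth–Emmons olefination under mild LiCl/amine conditions tolerates the enolisable α-alkoxy aldehyde and should give the thermodynamically favoured (E)-trisubstituted enone (acyl trans to CH2OPMB); no stereocentre is formed.

Step 2
Reactants: 3 (E)-enone
Product: 4 (E)-2-(tert-butyldimethylsilyloxy)-5-[(4-methoxybenzyl)oxy]-3-methylpenta-1,3-diene
Conditions: TBSOTf, Et3N, CH2Cl2, 0 °C
Reagents that add atoms: tert-butyldimethylsilyl triflate, CC(C)(C)[Si](C)(C)OS(=O)(=O)C(F)(F)F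
Why: Soft enolisation of the methyl ketone on its methyl side (silyl triflate/amine enol silane formation) should give the cross-conjugated 2-silyloxy-1,3-diene with the (E) C10=C5 bond unchanged.

Step 3
Reactants: 4 2-silyloxy diene; 5 prop-2-ynal
Product: 6 (6R)-4-[(tert-butyldimethylsilyl)oxy]-6-{[(4-methoxybenzyl)oxy]methyl}-5-methylcyclohexa-1,4-diene-1-carbaldehyde (ring A; C5 stereocentre with 5α-H)
Conditions: α,α-diphenylprolinol-derived B-(o-tolyl)oxazaborolidine (20 mol %, enantiomer chosen for the 6R adduct), Tf2NH (18 mol %), CH2Cl2, −78 °C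
Reagents that add atoms: none
Why: The protonated oxazaborolidine binds the formyl group of 5, and the electron-rich diene 4 adds in a concerted but asynchronous [4+2] (Diels–Alder) cycloaddition in which C2 bonds to the alkyne β-carbon C3 and C5 to C4, so both ring-A bonds arise in one step. The closest known reaction types are the catalytic enantioselective Diels–Alder reactions of 2-silyloxy-1,3-dienes with enals and of acetylenic aldehydes with dienes under chiral boron Lewis acids. Ring A is closed by an intermolecular [4+2] cycloaddition, a six-membered carbocycle from a four-carbon and a two-carbon component. The only new stereocentre, C5, is set by the catalyst, which shields one face of the bound ynal so that the (E)-configured diene terminus C5 is attacked from one side only. The step needs regioselectivity (C1–O para to C4–CHO, the C5 side chain ortho to C4), which the large HOMO coefficient at C2 of the 2-silyloxy diene, reinforced by the C5 alkyl group, should secure, and it needs cycloaddition to win over 1,2-addition of the enol silane to the formyl group, which the s-cis bias of the 2,3-disubstituted diene and the low temperature should favour. The adduct keeps the C1=C10 enol silane and the C3=C4–C15 enal that the later steps use.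

Step 4
Reactants: 6 Diels–Alder adduct (enal)
Product: 7 [(6S)-4-[(tert-butyldimethylsilyl)oxy]-6-{[(4-methoxybenzyl)oxy]methyl}-5-methylcyclohexa-1,4-dien-1-yl]methanol
Conditions: i-Bu2AlH, CH2Cl2, −78 °C; Rochelle salt work-up
Reagents that add atoms: none
Why: 1,2-Reduction of the enal by the aluminium hydride gives the primary allylic alcohol (C15–OH) while the enol silane and the PMB ether are inert at −78 °C; no stereocentre changes.

Step 5
Reactants: 7 allylic alcohol
Product: 8 3β,4β-epoxy alcohol (oxirane across C3–C4 on the face of the C5 side chain, C15H2OH on C4, C1=C10 enol silane kept)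
Conditions: Ti(Oi-Pr)4, L-(+)-diethyl tartrate, t-BuOOH, 4 Å MS, CH2Cl2, −20 °C
Reagents that add atoms: tert-butyl hydroperoxide, CC(C)(C)OO
Why: Sharpless asymmetric epoxidation of the trisubstituted allylic alcohol, in which the titanium–L-tartrate complex should deliver oxygen to the β face of C3=C4 (reagent control over the shielding by the C5 side chain) and so set C3 and C4, while the uncoordinated enol silane is not epoxidised.

Step 6
Reactants: 8 3β,4β-epoxy alcohol
Product: 10 ring-A 3β-allylic alcohol bearing the C4=C15 methylene (C1=C10 enol silane; 5β-CH2OPMB; 5α-H), via epoxy iodide 9 (not isolated)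
Conditions: PPh3, I2, imidazole, THF, 0 °C; then Zn dust, EtOH, 60 °C
Reagents that add atoms: none
Why: Appel-type iodination of the primary alcohol followed by zinc-induced reductive β-elimination of the 2,3-epoxy iodide (epoxide-opening 1,3-transposition) should unveil the C4=C15 methylene and the C3 alkoxide without touching the C3–O bond, so the 3β configuration from step 5 is retained.

Step 7
Reactants: 10 3β-allylic alcohol
Product: 11 3β-TBS ether of 10
Conditions: TBSCl, imidazole, DMF, rt
Reagents that add atoms: tert-butyldimethylsilyl chloride, CC(C)(C)[Si](C)(C)Cl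
Why: Standard silylation of the secondary allylic alcohol protects O3 for the Lewis-acid, bromination and oxidation steps; no stereocentre changes.

Step 8
Reactants: 11 enol silane; 12 acrolein
Product: 13 ring-A keto aldehyde: 1-oxo-3β-(TBS-oxy)-4-methylidene-5β-[(PMB-oxy)methyl]-10β-methyl-10α-(3-oxopropyl)cyclohexane (5α-H)
Conditions: BF3·OEt2, i-PrOH, CH2Cl2, −78 °C
Reagents that add atoms: none
Why: Mukaiyama–Michael addition in which the tetrasubstituted enol silane attacks BF3-activated acrolein through C10 on the face anti to the pseudoaxial C5 side chain (held there by allylic strain with the C10 methyl and the C15 methylene), so C10 should become quaternary with C9 trans to C6 and the methyl β.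

Step 9
Reactants: 13 keto aldehyde; 14 methyl acrylate
Product: 15 Morita–Baylis–Hillman adduct of 13 (C7 carbinol, both epimers, carrying the C11(=C13H2)–C12O2Me unit)
Conditions: quinuclidine (0.5 equiv), MeOH (2 equiv), methyl acrylate (neat), rt
Reagents that add atoms: none
Why: Morita–Baylis–Hillman reaction, chemoselective for the unhindered aldehyde over the α-quaternary ketone; the new C7 carbinol centre forms unselectively, which is of no consequence because C7 becomes sp2 in step 10.

Step 10
Reactants: 15 Morita–Baylis–Hillman adduct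
Product: 16 (Z)-allylic bromide (C10 side chain C9H2–C8H2–C7H=C11(CO2Me)–C13H2Br)
Conditions: NBS, Me2S, CH2Cl2, −20 to 0 °C
Reagents that add atoms: N-bromosuccinimide, O=C1CCC(=O)N1Br
Why: Corey–Kim-type activation of the allylic alcohol and SN2′ attack of bromide should give the rearranged 2-(bromomethyl)enoate as the thermodynamically favoured (Z) isomer (C8 trans to the ester), leaving the ketone, the silyl ether and the PMB ether untouched.

Step 11
Reactants: 16 (Z)-allylic bromide
Product: 17 primary alcohol (C6–OH) of 16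
Conditions: DDQ, CH2Cl2/pH 7 buffer, 0 °C
Reagents that add atoms: none
Why: Oxidative cleavage of the PMB ether at its electron-rich benzylic position should free the C6 alcohol without affecting the allylic bromide, the TBS ether or the alkenes.

Step 12
Reactants: 17 primary alcohol
Product: 18 C6 aldehyde (cyclisation precursor)
Conditions: Dess–Martin periodinane, NaHCO3, CH2Cl2, 0 °C; used crude
Reagents that add atoms: none
Why: Buffered Dess–Martin oxidation gives the β,γ-unsaturated aldehyde under non-basic conditions, so C5 should not epimerise and C4=C15 should not move into conjugation.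

Step 13
Reactants: 18 C6 aldehyde
Product: 19 methyl 6α-hydroxy-1-oxo-3β-[(tert-butyldimethylsilyl)oxy]eudesma-4(15),11(13)-dien-12-oate (trans-decalin; 5α-H, 7α-H)
Conditions: CrCl2, THF, 0 °C to rt; pH 7 buffer work-up
Reagents that add atoms: none
Why: Nozaki–Hiyama-type intramolecular allylation in which the allylchromium species adds through its γ-carbon C7 to the C6 aldehyde via a chair six-membered transition state fused to the forming chair of ring B, which should place the C6–O bond and the C7 acrylate equatorial (6α-OH, 7α-H, trans) and give the trans-decalin, the aldehyde reacting far faster than the α-quaternary C1 ketone.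

Step 14
Reactants: 20 ethyl 2-(hydroxymethyl)acrylate
Product: 21 ethyl 2-{[(tert-butyldimethylsilyl)oxy]methyl}acrylate
Conditions: TBSCl, imidazole, DMF, rt
Reagents that add atoms: tert-butyldimethylsilyl chloride, CC(C)(C)[Si](C)(C)Cl
Why: Standard silylation of the primary allylic alcohol masks the side-chain hydroxyl for the esterification.

Step 15
Reactants: 21 silyl ether ester
Product: 22 2-{[(tert-butyldimethylsilyl)oxy]methyl}acrylic acid
Conditions: LiOH, THF/H2O, 0 °C; then aq. HCl to pH 3
Reagents that add atoms: lithium hydroxide, [Li+].[OH-]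
Why: Saponification of the ethyl ester (acyl–oxygen cleavage) at low temperature should give the acid with the TBS ether intact.

Step 16
Reactants: 19 hydroxy ester; 22 silyl-protected acid
Product: 24 methyl 6α-(2-{[(tert-butyldimethylsilyl)oxy]methyl}acryloyloxy)-1-oxo-3β-[(tert-butyldimethylsilyl)oxy]eudesma-4(15),11(13)-dien-12-oate, via mixed anhydride 23 (not isolated)
Conditions: 2,4,6-trichlorobenzoyl chloride, Et3N, toluene, rt; then 19, DMAP, rt
Reagents that add atoms: none
Why: Yamaguchi esterification in which DMAP attacks the mixed anhydride at the less hindered acryloyl carbonyl and the acylpyridinium acylates the hindered equatorial 6α-hydroxyl with retention at C6, which should outpace lactonisation onto C12.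

Step 17
Reactants: 24 keto diester
Product: 25 methyl 1β-hydroxy-6α-(2-{[(tert-butyldimethylsilyl)oxy]methyl}acryloyloxy)-3β-[(tert-butyldimethylsilyl)oxy]eudesma-4(15),11(13)-dien-12-oate
Conditions: NaBH4, CeCl3·7H2O, MeOH, −40 °C
Reagents that add atoms: none
Why: Luche reduction in which hydride attacks the C1 ketone axially from the α face, opposite the axial C14 methyl, to give the equatorial 1β-alcohol, while CeCl3 suppresses conjugate reduction of the two acrylate esters.

Step 18
Reactants: 25 bis-silyl ether
Product: 26 methyl 1β,3β-dihydroxy-6α-[2-(hydroxymethyl)acryloyloxy]eudesma-4(15),11(13)-dien-12-oate (CNP0247525.1)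
Conditions: HF·pyridine, pyridine/THF, 0 °C to rt
Reagents that add atoms: none
Why: Buffered fluoride cleavage of both TBS ethers should leave the two acrylate esters and the allylic alcohol intact and changes no stereocentre.

Compound list
1 | 2-[(4-methoxybenzyl)oxy]acetaldehyde | COc1ccc(COCC=O)cc1 | starting material
2 | diethyl (3-oxobutan-2-yl)phosphonate | CCOP(=O)(OCC)C(C)C(C)=O | starting material
3 | (E)-5-[(4-methoxybenzyl)oxy]-3-methylpent-3-en-2-one | CC(=O)/C(C)=C/COCc1ccc(OC)cc1 | intermediate
4 | (E)-2-(tert-butyldimethylsilyloxy)-5-[(4-methoxybenzyl)oxy]-3-methylpenta-1,3-diene | C=C(O[Si](C)(C)C(C)(C)C)/C(C)=C/COCc1ccc(OC)cc1 | intermediate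
5 | prop-2-ynal | C#CC=O | starting material
6 | (6R)-4-[(tert-butyldimethylsilyl)oxy]-6-{[(4-methoxybenzyl)oxy]methyl}-5-methylcyclohexa-1,4-diene-1-carbaldehyde | COc1ccc(COC[C@H]2C(C=O)=CCC(O[Si](C)(C)C(C)(C)C)=C2C)cc1 | intermediate
7 | [(6S)-4-[(tert-butyldimethylsilyl)oxy]-6-{[(4-methoxybenzyl)oxy]methyl}-5-methylcyclohexa-1,4-dien-1-yl]methanol | COc1ccc(COC[C@H]2C(CO)=CCC(O[Si](C)(C)C(C)(C)C)=C2C)cc1 | intermediate
8 | 3β,4β-epoxy alcohol of 7 (C15H2OH on C4) | COc1ccc(COC[C@H]2[C@@]3(CO)O[C@H]3CC(O[Si](C)(C)C(C)(C)C)=C2C)cc1 | intermediate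
9 | 3β,4β-epoxy iodide (C15H2I) | COc1ccc(COC[C@H]2[C@@]3(CI)O[C@H]3CC(O[Si](C)(C)C(C)(C)C)=C2C)cc1 | intermediate
10 | ring-A 3β-allylic alcohol with C4=C15 methylene, C1=C10 TBS enol ether, 5β-CH2OPMB | COc1ccc(COC[C@H]2C(=C)[C@@H](O)CC(O[Si](C)(C)C(C)(C)C)=C2C)cc1 | intermediate
11 | 3β-TBS ether of 10 | COc1ccc(COC[C@H]2C(=C)[C@@H](O[Si](C)(C)C(C)(C)C)CC(O[Si](C)(C)C(C)(C)C)=C2C)cc1 | intermediate
12 | acrolein | C=CC=O | starting material
13 | 1-oxo-3β-(TBS-oxy)-4-methylidene-5β-[(PMB-oxy)methyl]-10β-methyl-10α-(3-oxopropyl)cyclohexane | COc1ccc(COC[C@H]2C(=C)[C@@H](O[Si](C)(C)C(C)(C)C)CC(=O)[C@]2(C)CCC=O)cc1 | intermediate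
14 | methyl acrylate | C=CC(=O)OC | starting material
15 | Morita–Baylis–Hillman adduct of 13 (C7 carbinol, both epimers) | COc1ccc(COC[C@H]2C(=C)[C@@H](O[Si](C)(C)C(C)(C)C)CC(=O)[C@]2(C)CCC(O)C(=C)C(=O)OC)cc1 | intermediate
16 | (Z)-allylic bromide, methyl 2-(bromomethyl)pent-2-enoate side chain on C10 | COc1ccc(COC[C@H]2C(=C)[C@@H](O[Si](C)(C)C(C)(C)C)CC(=O)[C@]2(C)CC/C=C(\CBr)C(=O)OC)cc1 | intermediate
17 | C6 primary alcohol of 16 | OC[C@H]1C(=C)[C@@H](O[Si](C)(C)C(C)(C)C)CC(=O)[C@]1(C)CC/C=C(\CBr)C(=O)OC | intermediate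
18 | C6 aldehyde | O=C[C@H]1C(=C)[C@@H](O[Si](C)(C)C(C)(C)C)CC(=O)[C@]1(C)CC/C=C(\CBr)C(=O)OC | intermediate
19 | methyl 6α-hydroxy-1-oxo-3β-[(tert-butyldimethylsilyl)oxy]eudesma-4(15),11(13)-dien-12-oate | O[C@@H]1[C@H]2C(=C)[C@@H](O[Si](C)(C)C(C)(C)C)CC(=O)[C@]2(C)CC[C@H]1C(=C)C(=O)OC | intermediate
20 | ethyl 2-(hydroxymethyl)acrylate | C=C(CO)C(=O)OCC | starting material
21 | ethyl 2-{[(tert-butyldimethylsilyl)oxy]methyl}acrylate | C=C(CO[Si](C)(C)C(C)(C)C)C(=O)OCC | intermediate
22 | 2-{[(tert-butyldimethylsilyl)oxy]methyl}acrylic acid | C=C(CO[Si](C)(C)C(C)(C)C)C(=O)O | intermediate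
23 | mixed anhydride of 22 with 2,4,6-trichlorobenzoic acid | C=C(CO[Si](C)(C)C(C)(C)C)C(=O)OC(=O)c1c(Cl)cc(Cl)cc1Cl | intermediate
24 | methyl 6α-(2-{[(tert-butyldimethylsilyl)oxy]methyl}acryloyloxy)-1-oxo-3β-[(tert-butyldimethylsilyl)oxy]eudesma-4(15),11(13)-dien-12-oate | C=C(CO[Si](C)(C)C(C)(C)C)C(=O)O[C@@H]1[C@H]2C(=C)[C@@H](O[Si](C)(C)C(C)(C)C)CC(=O)[C@]2(C)CC[C@H]1C(=C)C(=O)OC | intermediate
25 | methyl 1β-hydroxy-6α-(2-{[(tert-butyldimethylsilyl)oxy]methyl}acryloyloxy)-3β-[(tert-butyldimethylsilyl)oxy]eudesma-4(15),11(13)-dien-12-oate | C=C(CO[Si](C)(C)C(C)(C)C)C(=O)O[C@@H]1[C@H]2C(=C)[C@@H](O[Si](C)(C)C(C)(C)C)C[C@@H](O)[C@]2(C)CC[C@H]1C(=C)C(=O)OC | intermediate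
26 | methyl (1R,3S,5S,6S,7S,10R)-1,3-dihydroxy-6-[2-(hydroxymethyl)acryloyloxy]eudesma-4(15),11(13)-dien-12-oate (CNP0247525.1) | C=C(CO)C(=O)O[C@@H]1[C@H]2C(=C)[C@@H](O)C[C@@H](O)[C@]2(C)CC[C@H]1C(=C)C(=O)OC | target

Total step count: 18. Longest linear sequence: 16 steps (steps 1–13 and 16–18); steps 14–15 make the side-chain acid.

Steps most likely to fail

1. Step 3 (key Diels–Alder). The catalyst may discriminate the two faces poorly with an acetylenic aldehyde, and 1,2-addition of the enol silane to the activated formyl group may compete with cycloaddition. Fallback by auxiliary control, setting out from 4: a Diels–Alder reaction of 4 with the known dienophile 4-benzyl-3-propioloyloxazolidin-2-one (Et2AlCl, CH2Cl2, −78 °C) would give the N-acyl oxazolidinone cyclohexadiene adduct F1, in which C5 is set by the auxiliary (taken as the enantiomer that leads to 7). LiBH4 reduction of the imide would then give the allylic alcohol and return the auxiliary; this comes back to the route at 7.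

2. Step 5 (asymmetric epoxidation). The reagent must deliver oxygen to the β face, which the pseudoaxial C5 side chain shields, so the mismatched pairing may erode or reverse the facial selectivity. Fallback by substrate control and inversion, setting out from 7: hydroxyl-directed epoxidation (VO(acac)2, t-BuOOH, CH2Cl2) should place the oxirane on the open α face and give the 3α,4α-epoxy alcohol F2. The iodination/zinc sequence of step 6, through the 3α,4α-epoxy iodide F3, would give the 3α-allylic alcohol F4. Mitsunobu inversion with 4-nitrobenzoic acid (PPh3, DIAD, THF) would give the 3β 4-nitrobenzoate F5, and K2CO3 in MeOH would release the 3β-alcohol; this comes back to the route at 10.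

3. Step 13 (chromium-mediated ring closure). The β,γ-unsaturated aldehyde may isomerise or epimerise at C5 before it cyclises, the relative configuration at C6/C7 may be set poorly, the chromium alkoxide may lactonise onto C12, or the allylmetal may add to the C1 ketone. Fallback by a carbonyl-ene closure, setting out from 13: Wittig olefination of the side-chain aldehyde with isopropylidenetriphenylphosphorane would give the trisubstituted alkene F6. DDQ would give the C6 alcohol F7 and Dess–Martin periodinane the C6 aldehyde F8. ZnBr2 in CH2Cl2 would promote the intramolecular carbonyl-ene cyclisation (the citronellal-to-isopulegol mode, all-equatorial chair) to the 6α-hydroxy-7β-isopropenyl trans-decalin F9. Yamaguchi esterification with 22 would give the 6α-acrylate ester F10; SeO2 with t-BuOOH would oxidise the isopropenyl methyl (C12) to the enal F11; NaClO2 would give the C12 acid F12, and TMSCHN2 would give its methyl ester; this comes back to the route at 24.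

Further compounds
F1 | step 3 | 4-benzyl-3-{[(6R)-4-(TBS-oxy)-6-(PMB-oxymethyl)-5-methylcyclohexa-1,4-dien-1-yl]carbonyl}oxazolidin-2-one (the structure does not show the hand of the auxiliary) | COc1ccc(COC[C@H]2C(C(=O)N3C(Cc4ccccc4)COC3=O)=CCC(O[Si](C)(C)C(C)(C)C)=C2C)cc1
F2 | step 5 | 3α,4α-epoxy alcohol (C3/C4 epimer pair of 8) | COc1ccc(COC[C@H]2[C@]3(CO)O[C@@H]3CC(O[Si](C)(C)C(C)(C)C)=C2C)cc1
F3 | step 5 | 3α,4α-epoxy iodide | COc1ccc(COC[C@H]2[C@]3(CI)O[C@@H]3CC(O[Si](C)(C)C(C)(C)C)=C2C)cc1
F4 | step 5 | 3α-allylic alcohol (3-epimer of 10) | COc1ccc(COC[C@H]2C(=C)[C@H](O)CC(O[Si](C)(C)C(C)(C)C)=C2C)cc1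
F5 | step 5 | 3β 4-nitrobenzoate of 10 | COc1ccc(COC[C@H]2C(=C)[C@@H](OC(=O)c3ccc(cc3)[N+](=O)[O-])CC(O[Si](C)(C)C(C)(C)C)=C2C)cc1
F6 | step 13 | 10α-(4-methylpent-3-enyl) ketone from 13 | COc1ccc(COC[C@H]2C(=C)[C@@H](O[Si](C)(C)C(C)(C)C)CC(=O)[C@]2(C)CCC=C(C)C)cc1
F7 | step 13 | C6 alcohol of F6 | OC[C@H]1C(=C)[C@@H](O[Si](C)(C)C(C)(C)C)CC(=O)[C@]1(C)CCC=C(C)C
F8 | step 13 | C6 aldehyde of F6 | O=C[C@H]1C(=C)[C@@H](O[Si](C)(C)C(C)(C)C)CC(=O)[C@]1(C)CCC=C(C)C
F9 | step 13 | 6α-hydroxy-3β-(TBS-oxy)eudesma-4(15),11-dien-1-one | O[C@@H]1[C@H]2C(=C)[C@@H](O[Si](C)(C)C(C)(C)C)CC(=O)[C@]2(C)CC[C@H]1C(C)=C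
F10 | step 13 | 6α-(2-{[(TBS)oxy]methyl}acryloyloxy)-3β-(TBS-oxy)eudesma-4(15),11-dien-1-one | C=C(CO[Si](C)(C)C(C)(C)C)C(=O)O[C@@H]1[C@H]2C(=C)[C@@H](O[Si](C)(C)C(C)(C)C)CC(=O)[C@]2(C)CC[C@H]1C(C)=C
F11 | step 13 | C12 enal of F10 (eudesma-4(15),11(13)-dien-12-al) | C=C(CO[Si](C)(C)C(C)(C)C)C(=O)O[C@@H]1[C@H]2C(=C)[C@@H](O[Si](C)(C)C(C)(C)C)CC(=O)[C@]2(C)CC[C@H]1C(=C)C=O
F12 | step 13 | C12 carboxylic acid corresponding to 24 | C=C(CO[Si](C)(C)C(C)(C)C)C(=O)O[C@@H]1[C@H]2C(=C)[C@@H](O[Si](C)(C)C(C)(C)C)CC(=O)[C@]2(C)CC[C@H]1C(=C)C(=O)O
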